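The flavone is cut at C2 of the pyranone (ring C). C2 is a single acyl-level carbon lying between C3 and C1' of ring B, so it can be delivered as carbon monoxide. One palladium-catalysed carbonylative coupling unites commercial 1-bromo-2,3,4-trimethoxybenzene, CO and the acetyl methyl group of commercial 2-hydroxy-4,5-dimethoxyacetophenone, forging C1'–C2 and C2–C3 and giving the o-hydroxyaryl 1,3-diketone with all five methoxy groups in place. Both partners are used unprotected: the free ortho phenol is an asset, since any O-aroylated material funnels to the same diketone by base-induced acyl transfer. Acid-catalysed cyclodehydration (O1–C2) then closes ring C.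

Key step: step 1

Remark on the chemistry: the target is read as 6,7-dimethoxy-2-(2,3,4-trimethoxyphenyl)-4H-chromen-4-one, which is achiral, so no stereocentre has to be set. Acetophenone C1, C2-OH, C4-OMe and C5-OMe map onto C4a, O1/C8a, C7-OMe and C6-OMe, and the brominated carbon becomes C1'. Both organic starting materials and CO are taken as purchased.

Step 1
Reactants: 1 1-(2-hydroxy-4,5-dimethoxyphenyl)ethanone; 2 1-bromo-2,3,4-trimethoxybenzene; 3 carbon monoxide
Product: 5 1-(2-hydroxy-4,5-dimethoxyphenyl)-3-(2,3,4-trimethoxyphenyl)propane-1,3-dione, via aryl ester 4 (not isolated)
Conditions: Pd(OAc)2 (4 mol%), 1,4-bis(diphenylphosphino)butane (8 mol%), 1,8-diazabicyclo[5.4.0]undec-7-ene (DBU, 3 equiv), 2 (1.1 equiv), CO (10 bar, autoclave), dry DMSO, 110 °C; then 1 M HCl, EtOAc extraction; crude 5 carried on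
Reagents that add atoms: none
Why: Pd(OAc)2 is reduced under CO and phosphine to zerovalent palladium, which adds oxidatively to the C–Br bond of 2; CO insertion gives the 2,3,4-trimethoxybenzoyl complex of divalent palladium, and the DBU phenoxide of 1 takes up the acyl group to give aryl ester 4 and return the catalyst. In the same hot DBU/DMSO medium the acetyl group of 4 is enolised and attacks the adjacent ester carbonyl through a six-membered transition state (Baker–Venkataraman acyl transfer), so the CO-derived carbon ends bonded to C3, and the chelated diketonate of 5 acts as the thermodynamic sink. The closest known reaction type is the palladium-catalysed carbonylative alpha-arylation of ketones with aryl halides, which is established for 2-hydroxyacetophenones. No ring is closed and no stereocentre is formed in this step. Two selectivities are needed: carbonylative over direct coupling, secured by CO pressure because insertion into the aryl–palladium bond outpaces phenoxide or enolate arylation, and C- over O-acylation, secured by the ortho relationship of phenol and acetyl group, which lets any O-acyl product drain to 5 while direct enolate capture leads to 5 as well. Oxidative addition of the electron-rich, ortho-substituted bromide is the slow event, hence the chelating, alkyl-bridged bisphosphine, the slight excess of 2 and 110 °C.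

Step 2
Reactants: 5 1-(2-hydroxy-4,5-dimethoxyphenyl)-3-(2,3,4-trimethoxyphenyl)propane-1,3-dione
Product: 7 6,7-dimethoxy-2-(2,3,4-trimethoxyphenyl)-4H-chromen-4-one, via cyclic hemiketal 6 (not isolated)
Conditions: conc. H2SO4 (0.5 equiv), glacial AcOH, 95 °C, 1 h; pour onto ice-water, filter, recrystallise from EtOH
Reagents that add atoms: none
Why: This is the acid-catalysed cyclodehydration that ends the classical Baker–Venkataraman flavone synthesis: the phenolic oxygen adds to the protonated aroyl carbonyl (6-exo-trig, O1–C2) to give racemic hemiketal 6, which loses water to the conjugated 4-pyranone, while the aryl methyl ethers should tolerate brief heating in acetic acid with a little sulfuric acid and any material already cyclised in step 1 passes through unchanged.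

Compound list
1 | 1-(2-hydroxy-4,5-dimethoxyphenyl)ethanone | CC(=O)c1cc(OC)c(OC)cc1O | starting material
2 | 1-bromo-2,3,4-trimethoxybenzene | COc1ccc(Br)c(OC)c1OC | starting material
3 | carbon monoxide | [C-]#[O+] | starting material
4 | 2-acetyl-4,5-dimethoxyphenyl 2,3,4-trimethoxybenzoate | CC(=O)c1cc(OC)c(OC)cc1OC(=O)c1ccc(OC)c(OC)c1OC | intermediate (not isolated)
5 | 1-(2-hydroxy-4,5-dimethoxyphenyl)-3-(2,3,4-trimethoxyphenyl)propane-1,3-dione | COc1cc(O)c(C(=O)CC(=O)c2ccc(OC)c(OC)c2OC)cc1OC | intermediate
6 | 2-hydroxy-6,7-dimethoxy-2-(2,3,4-trimethoxyphenyl)-2,3-dihydro-4H-chromen-4-one (racemic hemiketal) | COc1cc2OC(O)(c3ccc(OC)c(OC)c3OC)CC(=O)c2cc1OC | intermediate (not isolated)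
7 | 6,7-dimethoxy-2-(2,3,4-trimethoxyphenyl)-4H-chromen-4-one | COc1cc2oc(-c3ccc(OC)c(OC)c3OC)cc(=O)c2cc1OC | target

Total step count: 2
Longest linear sequence: 2 steps (1 to 7)

Steps most likely to fail (the route has only two steps, so both are ranked, the riskier first)

1. Step 1. Several processes could stall it:
- Oxidative addition of the electron-rich, ortho-substituted bromide may be too slow under CO pressure, so the catalyst decays to inactive palladium before conversion is complete.
- Acyl transfer may stop at the O-ester stage.
- Adventitious water may intercept the acyl palladium species.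

The fallback replaces catalysis by the stoichiometric Baker–Venkataraman sequence. It sets out from 1 and comes back to the route at 5. Commercial 2,3,4-trimethoxybenzoic acid would be converted with oxalyl chloride and catalytic DMF in CH2Cl2 into 2,3,4-trimethoxybenzoyl chloride F1. F1 would acylate the phenol of 1 in pyridine with catalytic 4-dimethylaminopyridine at 0 °C to room temperature, giving 4, which is isolated in this variant. Powdered KOH in pyridine at 50 °C, followed by quenching with dilute acetic acid, should then rearrange 4 to 5.

2. Step 2. The processes to fear are:
- incomplete dehydration, with material resting at the hemiketal stage;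
- acid-promoted retro-Claisen cleavage of the diketone;
- loss of a methyl ether on prolonged heating in strong acid, the 2'-methoxy group being the most exposed.

The fallback avoids the diketone and acid altogether by the chalcone route. It sets out from 1 and comes back to the route at 7. Claisen–Schmidt condensation of 1 with commercial 2,3,4-trimethoxybenzaldehyde (KOH, EtOH, room temperature) should give (E)-1-(2-hydroxy-4,5-dimethoxyphenyl)-3-(2,3,4-trimethoxyphenyl)prop-2-en-1-one F2. Oxidative cyclisation of F2 with catalytic iodine in DMSO at 120–130 °C should then give 7 directly, by oxa-Michael closure and dehydrogenation with DMSO as the terminal oxidant.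

Further compounds
F1 | step 1 | 2,3,4-trimethoxybenzoyl chloride | COc1ccc(C(Cl)=O)c(OC)c1OC
F2 | step 2 | (E)-1-(2-hydroxy-4,5-dimethoxyphenyl)-3-(2,3,4-trimethoxyphenyl)prop-2-en-1-one | COc1cc(O)c(C(=O)/C=C/c2ccc(OC)c(OC)c2OC)cc1OC
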